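## Retrosynthetic overview

- Coloratanin A is an isoflavone with no stereocentre. The last step only removes the two silyl ethers of ring B (aryl O–SiMe2tBu, tertiary O–SiEt3).
- The strategy rests on ring A (C4a, C5, C6, C7, C8, C8a), a phloroglucinol with oxygens on C5 and C7 and the prenyl group on C6. C5–C8 map onto a 1,3-dioxygenated 2-prenylbutadiene, and C4a=C8a is one double bond of a 4-pyranone (ring C) that already carries O1 on C8a.
- Ring A is therefore cut at C8–C8a and C4a–C5. The partners are a 1-methoxy-1,3-bis(trimethylsilyloxy)-2-prenylbutadiene and a 3-aryl-5-(p-tolylsulfinyl)-4-pyranone; loss of p-toluenesulfenic acid and methanol aromatises the adduct.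
- The pyranone comes from 3,5-dibromo-4H-pyran-4-one by one Suzuki coupling with the ring B boronate, then C–S coupling and S-oxidation. Ring B comes from dihydrocoumarin, the diene from methyl acetoacetate and prenyl bromide.
- Ring order: rings B and C are bought as benzene and pyranone rings; ring A is the only ring made, and it is made last.

Key step: step 12

Assumption: 3,5-dibromo-4H-pyran-4-one is taken as purchasable; the sulfoxide is racemic at sulfur and the cycloadduct is a diastereomer mixture, which is harmless because every stereocentre is destroyed on aromatisation.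

## Route

Step 1
Reactants: 1 dihydrocoumarin
Product: 2 2-(3-hydroxy-3-methylbutyl)phenol
Conditions: MeMgBr (3.5 equiv), THF, 0 °C → rt; sat. aq. NH4Cl
Reagents that add atoms: methylmagnesium bromide, C[Mg]Br
Why: Double Grignard addition to the aryl lactone carbonyl should open the ring to the tertiary carbinol and the phenol, and the near-neutral quench avoids acid-catalysed closure to a 2,2-dimethylchroman.

Step 2
Reactants: 2 2-(3-hydroxy-3-methylbutyl)phenol
Product: 3 4-bromo-2-(3-hydroxy-3-methylbutyl)phenol
Conditions: NBS (1.0 equiv), MeCN, −10 → 0 °C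
Reagents that add atoms: N-bromosuccinimide, O=C1CCC(=O)N1Br
Why: Electrophilic aromatic bromination of a 2-alkylphenol with NBS in acetonitrile should go para to the hydroxyl, and it gives succinimide instead of HBr, so the acid-sensitive tertiary alcohol is left alone.

Step 3
Reactants: 3 4-bromo-2-(3-hydroxy-3-methylbutyl)phenol
Product: 4 4-[5-bromo-2-(tert-butyldimethylsilyloxy)phenyl]-2-methylbutan-2-ol
Conditions: TBSCl, imidazole, DMF, rt
Reagents that add atoms: tert-butyldimethylsilyl chloride, CC(C)(C)[Si](C)(C)Cl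
Why: Silylation with the chlorosilane and imidazole is selective for the phenol, because the hindered tertiary alcohol does not react under these conditions.

Step 4
Reactants: 4 4-[5-bromo-2-(tert-butyldimethylsilyloxy)phenyl]-2-methylbutan-2-ol
Product: 5 1-bromo-4-(tert-butyldimethylsilyloxy)-3-(3-methyl-3-triethylsilyloxybutyl)benzene
Conditions: TESOTf, 2,6-lutidine, CH2Cl2, −78 → 0 °C
Reagents that add atoms: triethylsilyl triflate, CC[Si](CC)(CC)OS(=O)(=O)C(F)(F)F
Why: The silyl triflate with a hindered pyridine base silylates tertiary alcohols, and the triethylsilyl ether is later removable by fluoride together with the aryl silyl ether.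

Step 5
Reactants: 5 1-bromo-4-(tert-butyldimethylsilyloxy)-3-(3-methyl-3-triethylsilyloxybutyl)benzene
Product: 6 2-[4-(tert-butyldimethylsilyloxy)-3-(3-methyl-3-triethylsilyloxybutyl)phenyl]-4,4,5,5-tetramethyl-1,3,2-dioxaborolane
Conditions: B2pin2, Pd(dppf)Cl2 (3 mol%), KOAc, 1,4-dioxane, 85 °C
Reagents that add atoms: bis(pinacolato)diboron, CC1(C)OB(OC1(C)C)B1OC(C)(C)C(C)(C)O1
Why: Miyaura borylation of an aryl bromide with the weak base KOAc tolerates both silyl ethers and gives the pinacol boronate without homocoupling.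

Step 6
Reactants: 6 2-[4-(tert-butyldimethylsilyloxy)-3-(3-methyl-3-triethylsilyloxybutyl)phenyl]-4,4,5,5-tetramethyl-1,3,2-dioxaborolane; 7 3,5-dibromo-4H-pyran-4-one
Product: 8 3-bromo-5-[4-(tert-butyldimethylsilyloxy)-3-(3-methyl-3-triethylsilyloxybutyl)phenyl]-4H-pyran-4-one
Conditions: 7 (3 equiv), Pd(PPh3)4 (5 mol%), K3PO4, 1,4-dioxane/H2O (10:1), 60 °C
Reagents that add atoms: none
Why: Suzuki–Miyaura coupling at one of the two equivalent carbonyl-activated alkenyl C–Br bonds should give mainly the mono-aryl product when the cheap dibromide is in threefold excess and is recovered, and the mild phosphate base at moderate temperature should spare the pyranone and the aryl silyl ether.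

Step 7
Reactants: 8 3-bromo-5-[4-(tert-butyldimethylsilyloxy)-3-(3-methyl-3-triethylsilyloxybutyl)phenyl]-4H-pyran-4-one
Product: 9 3-[4-(tert-butyldimethylsilyloxy)-3-(3-methyl-3-triethylsilyloxybutyl)phenyl]-5-(p-tolylsulfanyl)-4H-pyran-4-one
Conditions: p-toluenethiol, Pd2(dba)3 (2.5 mol%), Xantphos (5 mol%), iPr2NEt, 1,4-dioxane, 90 °C
Reagents that add atoms: p-toluenethiol, Cc1ccc(S)cc1
Why: Palladium-catalysed C–S cross-coupling (Migita type, Xantphos ligand) of the alkenyl bromide with the thiol under a weak amine base keeps the free thiolate concentration low, so substitution at C5 should outrun conjugate addition to the pyranone.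

Step 8
Reactants: 9 3-[4-(tert-butyldimethylsilyloxy)-3-(3-methyl-3-triethylsilyloxybutyl)phenyl]-5-(p-tolylsulfanyl)-4H-pyran-4-one
Product: 10 3-[4-(tert-butyldimethylsilyloxy)-3-(3-methyl-3-triethylsilyloxybutyl)phenyl]-5-(p-tolylsulfinyl)-4H-pyran-4-one (racemic at sulfur)
Conditions: mCPBA (1.0 equiv), CH2Cl2, −78 → −30 °C
Reagents that add atoms: 3-chloroperoxybenzoic acid, OOC(=O)c1cccc(Cl)c1
Why: Sulfide-to-sulfoxide oxidation with one equivalent of peracid at low temperature is much faster than sulfone formation, and the substrate holds no other oxidisable group since the prenyl alkene is not yet present.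

Step 9
Reactants: 11 methyl acetoacetate; 12 prenyl bromide
Product: 13 methyl 2-acetyl-5-methylhex-4-enoate (racemic)
Conditions: K2CO3, acetone, reflux (11 in 1.5-fold excess)
Reagents that add atoms: none
Why: C-Alkylation of the acetoacetate enolate with the allylic bromide is a standard SN2 reaction, and the excess of the keto ester limits dialkylation.

Step 10
Reactants: 13 methyl 2-acetyl-5-methylhex-4-enoate
Product: 14 methyl 5-methyl-2-[1-(trimethylsilyloxy)ethylidene]hex-4-enoate (E/Z mixture)
Conditions: TMSCl, Et3N, hexane, rt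
Reagents that add atoms: trimethylsilyl chloride, C[Si](C)(C)Cl
Why: O-Silylation of the enolised keto ester under amine base gives the conjugated silyl enol ether, the usual first stage of a Chan-type diene synthesis.

Step 11
Reactants: 14 methyl 5-methyl-2-[1-(trimethylsilyloxy)ethylidene]hex-4-enoate
Product: 15 1-methoxy-2-(3-methylbut-2-enyl)-1,3-bis(trimethylsilyloxy)buta-1,3-diene (ketene acetal isomer mixture)
Conditions: LiN(iPr)2 (commercial solution), THF, −78 °C; then TMSCl, −78 → 0 °C
Reagents that add atoms: trimethylsilyl chloride, C[Si](C)(C)Cl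
Why: Vinylogous deprotonation of the methyl group by the lithium amide and O-silylation of the resulting dienolate give the 1-alkoxy-1,3-bis(silyloxy)diene, which is filtered from salts under argon and used at once.

Step 12
Reactants: 10 3-[4-(tert-butyldimethylsilyloxy)-3-(3-methyl-3-triethylsilyloxybutyl)phenyl]-5-(p-tolylsulfinyl)-4H-pyran-4-one; 15 1-methoxy-2-(3-methylbut-2-enyl)-1,3-bis(trimethylsilyloxy)buta-1,3-diene
Product: 18 5,7-dihydroxy-6-prenyl-3-[4-(tert-butyldimethylsilyloxy)-3-(3-methyl-3-triethylsilyloxybutyl)phenyl]chromen-4-one, via sulfinyl cycloadduct 16 (not isolated), via 5-methoxy-5,8-dihydrochromenone 17 (not isolated)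
Conditions: 15 (2.5 equiv), toluene, 0 → 70 °C; then silica gel, THF/H2O, rt
Reagents that add atoms: none
Why: The nucleophilic CH2 terminus of the diene (future C8) should add to the enone beta carbon C8a of 10 while the ketene acetal carbon (future C5) bonds to the sulfinyl-bearing C4a, in an asynchronous normal-demand [4+2] cycloaddition giving 16. Suprafacial addition leaves the sulfinyl group on C4a cis to the only beta hydrogen (on C8a), so thermal syn elimination of p-toluenesulfenic acid gives 17; on work-up the C5 ketal loses methanol, the dienone tautomerises and the two O–SiMe3 bonds are hydrolysed to give 18. The closest known reaction type is the Diels–Alder benzannulation of 1-alkoxy-1,3-bis(silyloxy)dienes with halogen- or sulfinyl-activated enones (haloquinones, 3-sulfinylchromones) followed by elimination. Ring A is closed as a six-membered carbocycle by intermolecular [4+2] union through the two bonds C8–C8a and C4a–C5; in the stepwise limit this is a vinylogous Mukaiyama–Michael addition followed by 6-exo-trig closure of the sulfinyl enolate carbon onto the silyloxycarbenium carbon. The stereocentres of 16 at C4a, C5, C8a and sulfur are transient and none survives in 18. The step needs regio- and site-selectivity: the polarised diene terminus and the doubly activated C4a (ketone and sulfinyl) fix the orientation, the sulfinyl group makes this double bond and not the aryl-bearing one the dienophile, the O1–C8a bond already present excludes an 8-prenyl isomer, and the silyl ethers on ring B keep protic groups away from the diene.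

Step 13
Reactants: 18 5,7-dihydroxy-6-prenyl-3-[4-(tert-butyldimethylsilyloxy)-3-(3-methyl-3-triethylsilyloxybutyl)phenyl]chromen-4-one
Product: 19 coloratanin A
Conditions: Bu4NF (3 equiv), AcOH (3 equiv), THF, 0 °C → rt
Reagents that add atoms: none
Why: Fluoride cleaves both the aryl tert-butyldimethylsilyl ether and the tertiary triethylsilyl ether, and the acetic acid buffer and absence of strong acid keep the prenyl group and the tertiary alcohol from cyclising onto the neighbouring phenols.

## Compound list

1 | dihydrocoumarin (chroman-2-one) | O=C1CCc2ccccc2O1 | starting material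
2 | 2-(3-hydroxy-3-methylbutyl)phenol | CC(C)(O)CCc1ccccc1O | intermediate
3 | 4-bromo-2-(3-hydroxy-3-methylbutyl)phenol | CC(C)(O)CCc1cc(Br)ccc1O | intermediate
4 | 4-[5-bromo-2-(tert-butyldimethylsilyloxy)phenyl]-2-methylbutan-2-ol | CC(C)(O)CCc1cc(Br)ccc1O[Si](C)(C)C(C)(C)C | intermediate
5 | 1-bromo-4-(tert-butyldimethylsilyloxy)-3-(3-methyl-3-triethylsilyloxybutyl)benzene | CC[Si](CC)(CC)OC(C)(C)CCc1cc(Br)ccc1O[Si](C)(C)C(C)(C)C | intermediate
6 | 2-[4-(tert-butyldimethylsilyloxy)-3-(3-methyl-3-triethylsilyloxybutyl)phenyl]-4,4,5,5-tetramethyl-1,3,2-dioxaborolane | CC[Si](CC)(CC)OC(C)(C)CCc1cc(B2OC(C)(C)C(C)(C)O2)ccc1O[Si](C)(C)C(C)(C)C | intermediate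
7 | 3,5-dibromo-4H-pyran-4-one | O=c1c(Br)cocc1Br | starting material
8 | 3-bromo-5-[4-(tert-butyldimethylsilyloxy)-3-(3-methyl-3-triethylsilyloxybutyl)phenyl]-4H-pyran-4-one | O=c1c(Br)cocc1-c1ccc(O[Si](C)(C)C(C)(C)C)c(CCC(C)(C)O[Si](CC)(CC)CC)c1 | intermediate
9 | 3-[4-(tert-butyldimethylsilyloxy)-3-(3-methyl-3-triethylsilyloxybutyl)phenyl]-5-(p-tolylsulfanyl)-4H-pyran-4-one | Cc1ccc(Sc2cocc(-c3ccc(O[Si](C)(C)C(C)(C)C)c(CCC(C)(C)O[Si](CC)(CC)CC)c3)c2=O)cc1 | intermediate
10 | 3-[4-(tert-butyldimethylsilyloxy)-3-(3-methyl-3-triethylsilyloxybutyl)phenyl]-5-(p-tolylsulfinyl)-4H-pyran-4-one, racemic at sulfur | Cc1ccc(S(=O)c2cocc(-c3ccc(O[Si](C)(C)C(C)(C)C)c(CCC(C)(C)O[Si](CC)(CC)CC)c3)c2=O)cc1 | intermediate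
11 | methyl acetoacetate | COC(=O)CC(C)=O | starting material
12 | prenyl bromide (1-bromo-3-methylbut-2-ene) | CC(C)=CCBr | starting material
13 | methyl 2-acetyl-5-methylhex-4-enoate, racemic | COC(=O)C(CC=C(C)C)C(C)=O | intermediate
14 | methyl 5-methyl-2-[1-(trimethylsilyloxy)ethylidene]hex-4-enoate, E/Z mixture | COC(=O)C(CC=C(C)C)=C(C)O[Si](C)(C)C | intermediate
15 | 1-methoxy-2-(3-methylbut-2-enyl)-1,3-bis(trimethylsilyloxy)buta-1,3-diene, ketene acetal isomer mixture | C=C(O[Si](C)(C)C)C(CC=C(C)C)=C(OC)O[Si](C)(C)C | intermediate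
16 | 5-methoxy-6-prenyl-4a-(p-tolylsulfinyl)-5,7-bis(trimethylsilyloxy)-3-[4-(tert-butyldimethylsilyloxy)-3-(3-methyl-3-triethylsilyloxybutyl)phenyl]-4a,5,8,8a-tetrahydrochromen-4-one, diastereomer mixture | COC1(O[Si](C)(C)C)C(CC=C(C)C)=C(O[Si](C)(C)C)CC2OC=C(c3ccc(O[Si](C)(C)C(C)(C)C)c(CCC(C)(C)O[Si](CC)(CC)CC)c3)C(=O)C12S(=O)c1ccc(C)cc1 | intermediate
17 | 5-methoxy-6-prenyl-5,7-bis(trimethylsilyloxy)-3-[4-(tert-butyldimethylsilyloxy)-3-(3-methyl-3-triethylsilyloxybutyl)phenyl]-5,8-dihydrochromen-4-one, racemic | COC1(O[Si](C)(C)C)C(CC=C(C)C)=C(O[Si](C)(C)C)CC2=C1C(=O)C(c1ccc(O[Si](C)(C)C(C)(C)C)c(CCC(C)(C)O[Si](CC)(CC)CC)c1)=CO2 | intermediate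
18 | 5,7-dihydroxy-6-prenyl-3-[4-(tert-butyldimethylsilyloxy)-3-(3-methyl-3-triethylsilyloxybutyl)phenyl]chromen-4-one | CC(C)=CCc1c(O)cc2occ(-c3ccc(O[Si](C)(C)C(C)(C)C)c(CCC(C)(C)O[Si](CC)(CC)CC)c3)c(=O)c2c1O | intermediate
19 | coloratanin A | CC(C)=CCc1c(O)cc2occ(-c3ccc(O)c(CCC(C)(C)O)c3)c(=O)c2c1O | target

## Step count and risk

Total steps: 13. Longest linear sequence: 10 steps (steps 1 to 8, then 12 and 13); the diene branch (steps 9 to 11) joins at step 12.

Steps most likely to fail:

1. Step 12. The pyranone double bond belongs to a weakly aromatic vinylogous ester and may react sluggishly. Conjugate addition at C8a may be followed by opening of the pyranone at O1–C8a instead of ring closure. The sulfenic acid released during the reaction may protodesilylate the diene before it has reacted. The fallback sets out from sulfide 9 and comes back to the route at 18 through 17. Oxidation of 9 with an excess of mCPBA (2.5 equiv, CH2Cl2, 0 °C → rt) should give 3-[4-(tert-butyldimethylsilyloxy)-3-(3-methyl-3-triethylsilyloxybutyl)phenyl]-5-(p-tolylsulfonyl)-4H-pyran-4-one F1. Its double bond is more electron-poor, and it cannot lose an acid thermally. Cycloaddition with 15 (toluene, rt → 60 °C) should give the sulfonyl cycloadduct F2 as a stable beta-keto sulfone. Ring formation is thereby separated from aromatisation: DBU (THF, 0 °C) induces E1cB loss of p-toluenesulfinate to 17, and the silica gel work-up of step 12 then gives 18.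

2. Step 7. Thiolate may add to C6 of the pyranone and open the ring, and the thiol may inhibit the palladium catalyst. The fallback sets out from bromide 8 and comes back at sulfoxide 10, bypassing 9 and step 8. Bromine–magnesium exchange with iPrMgCl·LiCl (THF, −40 °C) should give the 5-aryl-4-oxo-4H-pyran-3-ylmagnesium chloride F3. It is quenched at low temperature with methyl p-toluenesulfinate (Andersen-type sulfinylation), which delivers the sulfinyl group as an electrophile and gives 10 directly.

3. Step 6. Both C–Br bonds may be arylated, and aqueous base may open the pyranone or cleave the aryl silyl ether. The fallback sets out from aryl bromide 5 and comes back at 8 without water or base. Bromine–lithium exchange with n-BuLi (THF, −78 °C) gives [4-(tert-butyldimethylsilyloxy)-3-(3-methyl-3-triethylsilyloxybutyl)phenyl]lithium F4. ZnCl2 converts it into the corresponding arylzinc chloride F5. Negishi coupling of this with an excess of 7 (Pd(PPh3)4, THF, rt → 50 °C) should give 8.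

## Further compounds

F1 | step 12 | 3-[4-(tert-butyldimethylsilyloxy)-3-(3-methyl-3-triethylsilyloxybutyl)phenyl]-5-(p-tolylsulfonyl)-4H-pyran-4-one | Cc1ccc(S(=O)(=O)c2cocc(-c3ccc(O[Si](C)(C)C(C)(C)C)c(CCC(C)(C)O[Si](CC)(CC)CC)c3)c2=O)cc1
F2 | step 12 | 5-methoxy-6-prenyl-4a-(p-tolylsulfonyl)-5,7-bis(trimethylsilyloxy)-3-[4-(tert-butyldimethylsilyloxy)-3-(3-methyl-3-triethylsilyloxybutyl)phenyl]-4a,5,8,8a-tetrahydrochromen-4-one, diastereomer mixture | COC1(O[Si](C)(C)C)C(CC=C(C)C)=C(O[Si](C)(C)C)CC2OC=C(c3ccc(O[Si](C)(C)C(C)(C)C)c(CCC(C)(C)O[Si](CC)(CC)CC)c3)C(=O)C12S(=O)(=O)c1ccc(C)cc1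
F3 | step 7 | {5-[4-(tert-butyldimethylsilyloxy)-3-(3-methyl-3-triethylsilyloxybutyl)phenyl]-4-oxo-4H-pyran-3-yl}magnesium chloride | O=c1c([Mg]Cl)cocc1-c1ccc(O[Si](C)(C)C(C)(C)C)c(CCC(C)(C)O[Si](CC)(CC)CC)c1
F4 | step 6 | [4-(tert-butyldimethylsilyloxy)-3-(3-methyl-3-triethylsilyloxybutyl)phenyl]lithium | [Li]c1ccc(O[Si](C)(C)C(C)(C)C)c(CCC(C)(C)O[Si](CC)(CC)CC)c1
F5 | step 6 | [4-(tert-butyldimethylsilyloxy)-3-(3-methyl-3-triethylsilyloxybutyl)phenyl]zinc chloride | Cl[Zn]c1ccc(O[Si](C)(C)C(C)(C)C)c(CCC(C)(C)O[Si](CC)(CC)CC)c1
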